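**Plan**
- Ring C is the four-atom bridge O1–C2–C3–C4 across two ortho positions of ring A. Cutting O1–C2 and C3–C4 leaves a C4-methoxy ortho-quinone methide of ring A (phloroglucinaldehyde oxidation level) and the vinyl group C2=C3 on ring B, a 4-alkoxy-3,5-dimethoxystyrene.
- Further cuts: the C4 ketone back to the methyl ether, the aryl–vinyl bond of ring B, the C7''–C8'' bond of the side chain (anti aldol of an aryloxyacetyl imide with O-benzylvanillin) and the aryl ether O–C8''.
- Forward: the ring A acetal takes two steps and the side chain is built on the bromophenol of ring B in six. Ring C then closes in one inverse-demand oxa-[4+2] addition, and three steps adjust C4 and remove the protecting groups.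
- Stereochemistry: C7''/C8'' (1R,2S, erythro) come from a magnesium-catalysed anti aldol under (S)-oxazolidinone control. C2 (S) comes from the chiral Brønsted acid in the cycloaddition; the C4 centre of the cycloadduct is erased on oxidation.

Key step: step 9

Remark: the acid of step 9 is used as whichever enantiomer favours the styrene face that leads to 2S; a trial run shows the sense of induction.

**Step 1**
Reactants: 1 2,4,6-trihydroxybenzaldehyde
Product: 2 2,4-bis(benzyloxy)-6-hydroxybenzaldehyde
Conditions: BnBr (2.05 equiv), K2CO3 (2.2 equiv), DMF, 0 °C to rt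
Reagents that add atoms: benzyl bromide, BrCc1ccccc1
Why: Williamson etherification: the 4-hydroxyl and one ortho hydroxyl are benzylated, and the remaining ortho hydroxyl, hydrogen-bonded to the aldehyde, is the least nucleophilic and stays free.

**Step 2**
Reactants: 2 2,4-bis(benzyloxy)-6-hydroxybenzaldehyde
Product: 3 3,5-bis(benzyloxy)-2-(dimethoxymethyl)phenol
Conditions: HC(OMe)3 (5 equiv), MeOH, p-TsOH·H2O (1 mol %), rt; Et3N quench; used crude, kept cold over a trace of Et3N
Reagents that add atoms: trimethyl orthoformate, COC(OC)OC; methanol, CO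
Why: Acid-catalysed acetalisation with the orthoformate as water scavenger; the large excess of methanol should trap the stabilised oxocarbenium ion before ring A of a second molecule can, and the base quench keeps the labile acetal from reionising.

**Step 3**
Reactants: 4 4-bromo-2,6-dimethoxyphenol
Product: 5 (4-bromo-2,6-dimethoxyphenoxy)acetic acid
Conditions: ClCH2CO2H, NaOH, H2O, reflux; then HCl to pH 1
Reagents that add atoms: chloroacetic acid, OC(=O)CCl
Why: Williamson ether synthesis of the phenoxide with chloroacetate, the classical phenoxyacetic acid preparation; the primary halide is not hindered by the two ortho methoxy groups.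

**Step 4**
Reactants: 5 (4-bromo-2,6-dimethoxyphenoxy)acetic acid
Product: 7 (S)-4-benzyl-3-[(4-bromo-2,6-dimethoxyphenoxy)acetyl]oxazolidin-2-one, via mixed pivalic anhydride 6 (not isolated)
Conditions: PivCl, Et3N, THF, −20 °C; then (S)-4-benzyloxazolidin-2-one, LiCl, −20 °C to rt
Reagents that add atoms: (S)-4-benzyloxazolidin-2-one, O=C1N[C@@H](Cc2ccccc2)CO1
Why: N-Acylation of the oxazolidinone through the mixed anhydride, which is attacked at the unhindered aryloxyacetyl carbonyl; the auxiliary stereocentre is purchased.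

**Step 5**
Reactants: 7 (S)-4-benzyl-3-[(4-bromo-2,6-dimethoxyphenoxy)acetyl]oxazolidin-2-one; 8 4-benzyloxy-3-methoxybenzaldehyde
Product: 10 (S)-4-benzyl-3-[(2R,3R)-3-(4-benzyloxy-3-methoxyphenyl)-2-(4-bromo-2,6-dimethoxyphenoxy)-3-hydroxypropanoyl]oxazolidin-2-one, via trimethylsilyl ether 9 (not isolated)
Conditions: MgCl2 (20 mol %), Et3N (2 equiv), TMSCl (1.5 equiv), EtOAc, rt; then THF/1 M HCl, 0 °C
Reagents that add atoms: none
Why: Magnesium halide-catalysed direct anti-aldol addition of an N-acyloxazolidinone to a non-enolisable aromatic aldehyde: soft enolisation gives the magnesium-chelated Z-enolate, which should be attacked on the face away from the auxiliary benzyl group (sets the aryloxy carbon, R) through a boat transition state that places hydroxyl and aryloxy anti (sets the carbinol carbon, R), while silylation of the aldolate releases the metal.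

**Step 6**
Reactants: 10 (S)-4-benzyl-3-[(2R,3R)-3-(4-benzyloxy-3-methoxyphenyl)-2-(4-bromo-2,6-dimethoxyphenoxy)-3-hydroxypropanoyl]oxazolidin-2-one
Product: 11 (1R,2S)-1-(4-benzyloxy-3-methoxyphenyl)-2-(4-bromo-2,6-dimethoxyphenoxy)propane-1,3-diol
Conditions: NaBH4, THF/H2O (4:1), 0 °C to rt
Reagents that add atoms: none
Why: Borohydride reduction of the N-acyloxazolidinone (reductive auxiliary cleavage via the aldehyde) should give the primary alcohol without touching the two stereocentres or the aryl bromide.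

**Step 7**
Reactants: 11 (1R,2S)-1-(4-benzyloxy-3-methoxyphenyl)-2-(4-bromo-2,6-dimethoxyphenoxy)propane-1,3-diol
Product: 12 (4R,5S)-4-(4-benzyloxy-3-methoxyphenyl)-5-(4-bromo-2,6-dimethoxyphenoxy)-2,2-dimethyl-1,3-dioxane
Conditions: 2,2-dimethoxypropane, PPTS (cat.), acetone, rt
Reagents that add atoms: 2,2-dimethoxypropane, COC(C)(C)OC
Why: Acid-catalysed transketalisation closes the 1,3-dioxane in which the aryl and aryloxy groups are trans-diequatorial, and the weak acid should not ionise the benzylic C–O bond.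

**Step 8**
Reactants: 12 (4R,5S)-4-(4-benzyloxy-3-methoxyphenyl)-5-(4-bromo-2,6-dimethoxyphenoxy)-2,2-dimethyl-1,3-dioxane
Product: 13 (4R,5S)-4-(4-benzyloxy-3-methoxyphenyl)-5-(4-ethenyl-2,6-dimethoxyphenoxy)-2,2-dimethyl-1,3-dioxane
Conditions: vinylboronic acid pinacol ester, Pd(PPh3)4 (5 mol %), K2CO3, 1,4-dioxane/H2O, 85 °C
Reagents that add atoms: vinylboronic acid pinacol ester, C=CB1OC(C)(C)C(C)(C)O1
Why: Suzuki–Miyaura vinylation of an unhindered aryl bromide by zerovalent palladium; the acetonide and the benzyl ether are inert to the basic medium.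

**Step 9**
Reactants: 3 3,5-bis(benzyloxy)-2-(dimethoxymethyl)phenol; 13 (4R,5S)-4-(4-benzyloxy-3-methoxyphenyl)-5-(4-ethenyl-2,6-dimethoxyphenoxy)-2,2-dimethyl-1,3-dioxane
Product: 15 (2S,4S)-5,7-bis(benzyloxy)-2-{4-[(4R,5S)-4-(4-benzyloxy-3-methoxyphenyl)-2,2-dimethyl-1,3-dioxan-5-yl]oxy-3,5-dimethoxyphenyl}-4-methoxychromane, via methoxy ortho-quinone methide 14 (not isolated)
Conditions: chiral 3,3'-bis(2,4,6-triisopropylphenyl)-1,1'-binaphthyl-2,2'-diyl N-(trifluoromethylsulfonyl)phosphoramide (10 mol %, the enantiomer that gives 15), 5 Å MS, toluene, −40 °C; 3 (1.3 equiv) added slowly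
Reagents that add atoms: none
Why: Proposed new method: the chiral acid protonates one methoxy group of 3, methanol leaves with push from the ortho hydroxyl and the two benzyloxy donors, and the methoxy ortho-quinone methide 14 stays hydrogen-bonded to the chiral anion; the CH2 terminus of styrene 13 then attacks the methide carbon (C3–C4) while the developing benzylic cation, stabilised by ring B, is captured by the quinone methide oxygen (O1–C2) in an asynchronous inverse-demand oxa-[4+2] addition. The closest known reactions are the chiral N-triflylphosphoramide- and phosphoric acid-catalysed [4+2] additions of ortho-quinone methides from ortho-hydroxybenzyl alcohols to styrenes, the confined-acid intramolecular cycloaddition of salicylaldehyde-derived oxocarbenium quinone methides with simple alkenes, and the racemic acid-promoted coupling of salicylaldehydes, orthoformate and styrenes to 4-alkoxyflavans; new here is the intermolecular, enantioselective use of an acetal-derived alkoxy quinone methide. Ring C closes as a six-membered oxygen heterocycle by cycloaddition, with the C–C bond leading and the C–O bond closing last. C2 is set by the styrene face left open by the 3,3'-aryl walls of the catalyst while it holds the quinone methide oxygen, and C4 should arise mainly cis to the aryl group from the endo arrangement, which is immaterial because C4 becomes the ketone. Regioselectivity is needed and is fixed by polarity (nucleophilic CH2, electrophilic methide carbon); face selectivity is needed and must come from the catalyst alone, since the dioxane centres are too remote to help. Slow addition of 3 at low temperature with sieves to bind methanol should hold back Friedel–Crafts self-condensation on ring A, acid loss of the acetonide and reionisation of the C2–O1 bond of 15.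

**Step 10**
Reactants: 15 (2S,4S)-5,7-bis(benzyloxy)-2-{4-[(4R,5S)-4-(4-benzyloxy-3-methoxyphenyl)-2,2-dimethyl-1,3-dioxan-5-yl]oxy-3,5-dimethoxyphenyl}-4-methoxychromane
Product: 17 (2S)-5,7-bis(benzyloxy)-2-{4-[(4R,5S)-4-(4-benzyloxy-3-methoxyphenyl)-2,2-dimethyl-1,3-dioxan-5-yl]oxy-3,5-dimethoxyphenyl}chroman-4-one, via C4 hemiketal 16 (not isolated)
Conditions: DDQ (1.2 equiv), CH2Cl2/pH 7 phosphate buffer (10:1), 0 °C to rt
Reagents that add atoms: water, O
Why: DDQ oxidation of a benzylic ether: hydride is abstracted from C4, whose cation is stabilised by O1, the 5- and 7-benzyloxy groups and the methoxy group, water adds and the hemiketal loses methanol to the ketone, so both C4 epimers converge while the less activated C2–H and dioxane C–H bonds should be spared.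

**Step 11**
Reactants: 17 (2S)-5,7-bis(benzyloxy)-2-{4-[(4R,5S)-4-(4-benzyloxy-3-methoxyphenyl)-2,2-dimethyl-1,3-dioxan-5-yl]oxy-3,5-dimethoxyphenyl}chroman-4-one
Product: 18 (2S)-5,7-bis(benzyloxy)-2-{4-[(1R,2S)-1-(4-benzyloxy-3-methoxyphenyl)-1,3-dihydroxypropan-2-yl]oxy-3,5-dimethoxyphenyl}chroman-4-one
Conditions: AcOH/H2O/THF (3:1:1), 40 °C
Reagents that add atoms: none
Why: Acid hydrolysis of the isopropylidene ketal under weakly acidic, methanol-free conditions that should neither ionise the benzylic alcohol nor open the flavanone, which epimerises at C2 only through base-induced chalcone formation.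

**Step 12**
Reactants: 18 (2S)-5,7-bis(benzyloxy)-2-{4-[(1R,2S)-1-(4-benzyloxy-3-methoxyphenyl)-1,3-dihydroxypropan-2-yl]oxy-3,5-dimethoxyphenyl}chroman-4-one
Product: 19 (2S)-5,7-dihydroxy-2-{4-[(1R,2S)-1,3-dihydroxy-1-(4-hydroxy-3-methoxyphenyl)propan-2-yl]oxy-3,5-dimethoxyphenyl}chroman-4-one
Conditions: H2 (1 atm), 10% Pd/C, EtOAc/THF, rt, stopped at full conversion
Reagents that add atoms: none
Why: Hydrogenolysis of the three aryl benzyl ethers over palladium on carbon is much faster than cleavage of the secondary benzylic alcohol or the C2–O1 bond or reduction of the ketone, and the neutral medium keeps C2 and the erythro unit intact.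

**Compound list**
1 | 2,4,6-trihydroxybenzaldehyde | O=Cc1c(O)cc(O)cc1O | starting material
2 | 2,4-bis(benzyloxy)-6-hydroxybenzaldehyde | O=Cc1c(O)cc(OCc2ccccc2)cc1OCc1ccccc1 | intermediate
3 | 3,5-bis(benzyloxy)-2-(dimethoxymethyl)phenol (dimethyl acetal of 2) | COC(OC)c1c(O)cc(OCc2ccccc2)cc1OCc1ccccc1 | intermediate
4 | 4-bromo-2,6-dimethoxyphenol | COc1cc(Br)cc(OC)c1O | starting material
5 | (4-bromo-2,6-dimethoxyphenoxy)acetic acid | COc1cc(Br)cc(OC)c1OCC(=O)O | intermediate
6 | (4-bromo-2,6-dimethoxyphenoxy)acetic pivalic anhydride (not isolated) | COc1cc(Br)cc(OC)c1OCC(=O)OC(=O)C(C)(C)C | intermediate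
7 | (S)-4-benzyl-3-[(4-bromo-2,6-dimethoxyphenoxy)acetyl]oxazolidin-2-one | COc1cc(Br)cc(OC)c1OCC(=O)N1[C@@H](Cc2ccccc2)COC1=O | intermediate
8 | 4-benzyloxy-3-methoxybenzaldehyde (O-benzylvanillin) | COc1cc(C=O)ccc1OCc1ccccc1 | starting material
9 | O-trimethylsilyl ether of 10 (not isolated) | COc1cc([C@@H](O[Si](C)(C)C)[C@H](C(=O)N2[C@@H](Cc3ccccc3)COC2=O)Oc4c(OC)cc(Br)cc4OC)ccc1OCc5ccccc5 | intermediate
10 | (S)-4-benzyl-3-[(2R,3R)-3-(4-benzyloxy-3-methoxyphenyl)-2-(4-bromo-2,6-dimethoxyphenoxy)-3-hydroxypropanoyl]oxazolidin-2-one (anti aldol adduct) | COc1cc([C@@H](O)[C@H](C(=O)N2[C@@H](Cc3ccccc3)COC2=O)Oc4c(OC)cc(Br)cc4OC)ccc1OCc5ccccc5 | intermediate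
11 | (1R,2S)-1-(4-benzyloxy-3-methoxyphenyl)-2-(4-bromo-2,6-dimethoxyphenoxy)propane-1,3-diol (erythro) | COc1cc([C@@H](O)[C@H](CO)Oc2c(OC)cc(Br)cc2OC)ccc1OCc1ccccc1 | intermediate
12 | (4R,5S)-4-(4-benzyloxy-3-methoxyphenyl)-5-(4-bromo-2,6-dimethoxyphenoxy)-2,2-dimethyl-1,3-dioxane | COc1cc([C@H]2OC(C)(C)OC[C@@H]2Oc3c(OC)cc(Br)cc3OC)ccc1OCc1ccccc1 | intermediate
13 | (4R,5S)-4-(4-benzyloxy-3-methoxyphenyl)-5-(4-ethenyl-2,6-dimethoxyphenoxy)-2,2-dimethyl-1,3-dioxane | COc1cc([C@H]2OC(C)(C)OC[C@@H]2Oc3c(OC)cc(C=C)cc3OC)ccc1OCc1ccccc1 | intermediate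
14 | 3,5-bis(benzyloxy)-6-(methoxymethylidene)cyclohexa-2,4-dien-1-one (not isolated; geometry of the exocyclic double bond not fixed) | COC=C1C(=O)C=C(OCc2ccccc2)C=C1OCc1ccccc1 | intermediate
15 | (2S,4S)-5,7-bis(benzyloxy)-2-{4-[(4R,5S)-4-(4-benzyloxy-3-methoxyphenyl)-2,2-dimethyl-1,3-dioxan-5-yl]oxy-3,5-dimethoxyphenyl}-4-methoxychromane (2,4-cis drawn; the C4 epimer is carried along) | COc1cc([C@H]2OC(C)(C)OC[C@@H]2Oc3c(OC)cc([C@@H]4C[C@H](OC)c5c(OCc6ccccc6)cc(OCc6ccccc6)cc5O4)cc3OC)ccc1OCc1ccccc1 | intermediate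
16 | (2S)-4-hydroxy-4-methoxy hemiketal of 17 (not isolated; C4 configuration undefined) | COc1cc([C@H]2OC(C)(C)OC[C@@H]2Oc3c(OC)cc([C@@H]4CC(O)(OC)c5c(OCc6ccccc6)cc(OCc6ccccc6)cc5O4)cc3OC)ccc1OCc1ccccc1 | intermediate
17 | (2S)-5,7-bis(benzyloxy)-2-{4-[(4R,5S)-4-(4-benzyloxy-3-methoxyphenyl)-2,2-dimethyl-1,3-dioxan-5-yl]oxy-3,5-dimethoxyphenyl}chroman-4-one | COc1cc([C@H]2OC(C)(C)OC[C@@H]2Oc3c(OC)cc([C@@H]4CC(=O)c5c(OCc6ccccc6)cc(OCc6ccccc6)cc5O4)cc3OC)ccc1OCc1ccccc1 | intermediate
18 | (2S)-5,7-bis(benzyloxy)-2-{4-[(1R,2S)-1-(4-benzyloxy-3-methoxyphenyl)-1,3-dihydroxypropan-2-yl]oxy-3,5-dimethoxyphenyl}chroman-4-one | COc1cc([C@@H](O)[C@H](CO)Oc2c(OC)cc([C@@H]3CC(=O)c4c(OCc5ccccc5)cc(OCc5ccccc5)cc4O3)cc2OC)ccc1OCc1ccccc1 | intermediate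
19 | (2S)-5,7-dihydroxy-2-{4-[(1R,2S)-1,3-dihydroxy-1-(4-hydroxy-3-methoxyphenyl)propan-2-yl]oxy-3,5-dimethoxyphenyl}chroman-4-one (CNP0318401.1) | COc1cc([C@@H](O)[C@H](CO)Oc2c(OC)cc([C@@H]3CC(=O)c4c(O)cc(O)cc4O3)cc2OC)ccc1O | target

**Step count**
Total: 12 steps. Longest linear sequence: 10 steps (steps 3 to 12, from 4-bromo-2,6-dimethoxyphenol); the ring A branch (steps 1 and 2) joins at step 9.

**Steps most likely to fail**

Step 9: the catalyst may give poor face selectivity at C2 with a styrene that offers no hydrogen-bond donor. The styrene may also be lost to acid-induced oligomerisation, or the quinone methide may be captured by ring A of another molecule. The fallback forms the C2–aryl bond on a ready-made chromone by asymmetric conjugate arylation, a known entry to 2S-flavanones. It sets out from bromide 12: bromine–lithium exchange (n-BuLi, THF, −78 °C), B(OiPr)3 and work-up with aqueous NH4Cl would give the arylboronic acid F1. Purchased 5,7-dihydroxychromone F2 would be benzylated (BnBr, K2CO3, DMF, 60 °C) to 5,7-bis(benzyloxy)chromone F3. Addition of F1 to F3 with Pd(OCOCF3)2 and a chiral 4-tert-butyl-2-(pyridin-2-yl)oxazoline ligand (the enantiomer that delivers 2S; NH4PF6, H2O, 1,2-dichloroethane, 60 °C) should give flavanone 17, where the route is rejoined before step 11. Steps 8 to 10 and the ring A acetal then fall away.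

Step 5: the magnesium enolate of the α-aryloxy imide may add with poor anti selectivity or turn over sluggishly. The fallback sets C8'' by a boron syn aldol and corrects C7'' afterwards by oxidation and chelation-controlled reduction. It sets out from acid 5: acylation of (R)-4-benzyloxazolidin-2-one through anhydride 6, as in step 4, would give the enantiomeric imide F4. Bu2BOTf and iPr2NEt in CH2Cl2 at −78 to 0 °C, then aldehyde 8, should give the Evans syn adduct F5. NaBH4 in THF/H2O would cleave the auxiliary to the threo diol F6. DDQ in 1,4-dioxane should oxidise only the electron-rich benzylic alcohol, giving the hydroxy ketone F7. Zn(BH4)2 in Et2O at −20 °C should then reduce F7 under chelation between the carbonyl and the aryloxy oxygen to the erythro diol 11, where the route is rejoined before step 7.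

Step 10: hydride abstraction may occur at the wrong benzylic site (C2–H or the dioxane C–H next to the benzyloxyaryl ring), or oxidation may run on. The fallback changes the oxidation level in two stages without a hydride abstractor. It sets out from 15: PPTS in acetone/H2O at rt should exchange the labile C4 methoxy group for hydroxyl through the same stabilised cation to give the flavan-4-ol F8, with acetone as solvent holding the acetonide in place. Dess–Martin periodinane with NaHCO3 in CH2Cl2 would then oxidise F8 to 17, where the route is rejoined before step 11.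

**Further compounds**
F1 | step 9 | {4-[(4R,5S)-4-(4-benzyloxy-3-methoxyphenyl)-2,2-dimethyl-1,3-dioxan-5-yl]oxy-3,5-dimethoxyphenyl}boronic acid | COc1cc([C@H]2OC(C)(C)OC[C@@H]2Oc3c(OC)cc(B(O)O)cc3OC)ccc1OCc1ccccc1
F2 | step 9 | 5,7-dihydroxychromone (purchased starting material of the fallback) | O=c1ccoc2cc(O)cc(O)c12
F3 | step 9 | 5,7-bis(benzyloxy)chromone | O=c1ccoc2cc(OCc3ccccc3)cc(OCc3ccccc3)c12
F4 | step 5 | (R)-4-benzyl-3-[(4-bromo-2,6-dimethoxyphenoxy)acetyl]oxazolidin-2-one | COc1cc(Br)cc(OC)c1OCC(=O)N1[C@H](Cc2ccccc2)COC1=O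
F5 | step 5 | (R)-4-benzyl-3-[(2R,3S)-3-(4-benzyloxy-3-methoxyphenyl)-2-(4-bromo-2,6-dimethoxyphenoxy)-3-hydroxypropanoyl]oxazolidin-2-one (syn adduct) | COc1cc([C@H](O)[C@H](C(=O)N2[C@H](Cc3ccccc3)COC2=O)Oc4c(OC)cc(Br)cc4OC)ccc1OCc5ccccc5
F6 | step 5 | (1S,2S)-1-(4-benzyloxy-3-methoxyphenyl)-2-(4-bromo-2,6-dimethoxyphenoxy)propane-1,3-diol (threo) | COc1cc([C@H](O)[C@H](CO)Oc2c(OC)cc(Br)cc2OC)ccc1OCc1ccccc1
F7 | step 5 | (2S)-1-(4-benzyloxy-3-methoxyphenyl)-2-(4-bromo-2,6-dimethoxyphenoxy)-3-hydroxypropan-1-one | COc1cc(C(=O)[C@H](CO)Oc2c(OC)cc(Br)cc2OC)ccc1OCc1ccccc1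
F8 | step 10 | (2S,4S)-5,7-bis(benzyloxy)-2-{4-[(4R,5S)-4-(4-benzyloxy-3-methoxyphenyl)-2,2-dimethyl-1,3-dioxan-5-yl]oxy-3,5-dimethoxyphenyl}chroman-4-ol (cis drawn; C4 epimers both usable) | COc1cc([C@H]2OC(C)(C)OC[C@@H]2Oc3c(OC)cc([C@@H]4C[C@H](O)c5c(OCc6ccccc6)cc(OCc6ccccc6)cc5O4)cc3OC)ccc1OCc1ccccc1
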